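**Plan**

- The retrosynthesis first cuts all eight C–N bonds of the two imidazoles. Each imidazole is free at N–H, C4 and C5 and is held only through C2 by a benzylic CH2, so N1–C2–N3 maps onto an aldehyde carbon plus two ammonia and C4–C5 onto glyoxal. This leads back to the bis(arylacetaldehyde) 6.
- 6 is traced through diol 5 to diester 4. Its diaryl ether C–O bond (at C2 of the methoxy-bearing ring) is cut next, giving aryl bromide 2 and phenol 3; the C–Br bond of 2 is cut last.
- Forward: the two benzene rings are joined by a copper-catalysed ether coupling, both ester arms are brought to the aldehyde level (LiAlH4, then Dess–Martin), and both imidazole rings arise together in the last step.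
- Stereochemistry: the target has no stereocentre or other stereogenic element, so nothing has to be set; the constitution defines it fully.

Key step: step 5

**Route**

Step 1
Reactants: 1 methyl 2-(3-methoxyphenyl)acetate
Product: 2 methyl 2-(2-bromo-5-methoxyphenyl)acetate
Conditions: NBS (1.05 equiv), MeCN, 0 °C → rt, dark
Reagents that add atoms: N-bromosuccinimide, O=C1CCC(=O)N1Br
Why: Electrophilic aromatic bromination with NBS in a polar solvent should go para to the strongly directing methoxy group, which is also the position ortho to the CH2CO2Me arm, while the ionic conditions leave the benzylic C–H bonds alone.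

Step 2
Reactants: 2 methyl 2-(2-bromo-5-methoxyphenyl)acetate; 3 methyl 2-(3-hydroxyphenyl)acetate
Product: 4 methyl 2-[5-methoxy-2-[3-(2-methoxy-2-oxoethyl)phenoxy]phenyl]acetate
Conditions: CuI (10 mol%), N,N-dimethylglycine·HCl (30 mol%), Cs2CO3 (2 equiv), 1,4-dioxane, 90 °C, Ar
Reagents that add atoms: none
Why: The ligand-accelerated Ullmann diaryl ether coupling is established for electron-rich and ortho-substituted aryl bromides with phenols, and the carbonate base in dioxane should leave both methyl esters and their weakly acidic benzylic CH2 groups untouched.

Step 3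
Reactants: 4 methyl 2-[5-methoxy-2-[3-(2-methoxy-2-oxoethyl)phenoxy]phenyl]acetate
Product: 5 2-[3-[2-(2-hydroxyethyl)-4-methoxyphenoxy]phenyl]ethanol
Conditions: LiAlH4 (2.5 equiv), THF, 0 °C → rt; aqueous work-up
Reagents that add atoms: none
Why: Hydride reduction of esters with LiAlH4 goes fully to the primary alcohols on both arms and should not touch the diaryl ether or the aryl methyl ether.

Step 4
Reactants: 5 2-[3-[2-(2-hydroxyethyl)-4-methoxyphenoxy]phenyl]ethanol
Product: 6 2-[5-methoxy-2-[3-(2-oxoethyl)phenoxy]phenyl]acetaldehyde
Conditions: Dess–Martin periodinane (2.4 equiv), CH2Cl2, 0 °C → rt; crude product used at once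
Reagents that add atoms: none
Why: Dess–Martin oxidation turns primary 2-arylethanols into arylacetaldehydes at or below room temperature without over-oxidation and without base, which should limit enolisation of the sensitive dialdehyde.

Step 5
Reactants: 6 2-[5-methoxy-2-[3-(2-oxoethyl)phenoxy]phenyl]acetaldehyde; 7 glyoxal (two molecules are incorporated per molecule of 6)
Product: 9 Lepidine C, via bis(aldimine) 8 (not isolated)
Conditions: glyoxal 7 (40% aq., 6 equiv), NH4OAc (20 equiv), MeOH, 0 °C → rt; 6 added slowly as a dilute MeOH solution
Reagents that add atoms: ammonium acetate, CC(=O)[O-].[NH4+] (supplies the four nitrogen atoms)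
Why: This is a Debus–Radziszewski imidazole synthesis run on both arms at once: each aldehyde carbon condenses with ammonia to the aldimine 8, a second ammonia adds to give an N–C–N unit, and its two nitrogens condense in turn with the two carbonyl groups of one glyoxal. Each ring closes when the second nitrogen attacks the remaining glyoxal carbonyl, whose oxygen lies outside the forming ring (5-exo-trig); loss of water gives a 2H-imidazole that aromatises by shift of the C2 hydrogen to nitrogen, so four C–N bonds form per ring and eight in all. No stereocentre is created. The selectivity needed is that the enolisable arylacetaldehyde carbons act as one-carbon electrophiles toward nitrogen rather than as aldol partners and that both arms react to completion; the weakly acidic ammonia source in large excess, excess glyoxal, low temperature and slow addition of 6 should keep free aldehyde low and trap each imine as it forms. The two arms sit on different rings of the diaryl ether and cannot interfere with each other, and the aryl ethers are inert, so the N–H, C4/C5-unsubstituted imidazoles should arise without protecting groups.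

**Compound list**

1 | methyl 2-(3-methoxyphenyl)acetate | COC(=O)Cc1cccc(OC)c1 | starting material
2 | methyl 2-(2-bromo-5-methoxyphenyl)acetate | COC(=O)Cc1cc(OC)ccc1Br | intermediate
3 | methyl 2-(3-hydroxyphenyl)acetate | COC(=O)Cc1cccc(O)c1 | starting material
4 | methyl 2-[5-methoxy-2-[3-(2-methoxy-2-oxoethyl)phenoxy]phenyl]acetate | COC(=O)Cc1cccc(Oc2ccc(OC)cc2CC(=O)OC)c1 | intermediate
5 | 2-[3-[2-(2-hydroxyethyl)-4-methoxyphenoxy]phenyl]ethanol | COc1ccc(Oc2cccc(CCO)c2)c(CCO)c1 | intermediate
6 | 2-[5-methoxy-2-[3-(2-oxoethyl)phenoxy]phenyl]acetaldehyde | COc1ccc(Oc2cccc(CC=O)c2)c(CC=O)c1 | intermediate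
7 | glyoxal | O=CC=O | starting material
8 | 2-[2-[3-(2-iminoethyl)phenoxy]-5-methoxyphenyl]ethanimine (bis(aldimine)) | COc1ccc(Oc2cccc(CC=N)c2)c(CC=N)c1 | intermediate
9 | Lepidine C, 2-[[2-[3-(1H-imidazol-2-ylmethyl)phenoxy]-5-methoxyphenyl]methyl]-1H-imidazole | COc1ccc(Oc2cccc(Cc3ncc[nH]3)c2)c(Cc2ncc[nH]2)c1 | target

**Step count**

Total: 5 steps. Longest linear sequence: 5 steps (1 → 2 → 4 → 5 → 6 → 9); phenol 3 and glyoxal 7 enter as purchased materials.

**Steps most likely to fail**

Step 5. The enolisable dialdehyde may be consumed by aldol condensation and oligomerisation under the ammonia conditions, closure may stop after one arm, and glyoxal–ammonia self-condensation may use up reagent. The fallback avoids the aldehyde level altogether and sets out from diester 4. Trimethylaluminium-mediated condensation with ethylenediamine in hot toluene should convert both ester groups into 2-imidazolines, giving 2-[[2-[3-(4,5-dihydro-1H-imidazol-2-ylmethyl)phenoxy]-5-methoxyphenyl]methyl]-4,5-dihydro-1H-imidazole F1. Dehydrogenation of both imidazoline rings (PhI(OAc)2, K2CO3, DMSO, rt) should then return to the route at 9.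

Step 4. The bis(arylacetaldehyde) may enolise, condense with itself or oxidise further during the oxidation and its work-up, so that little monomeric dialdehyde is recovered. The fallback reaches the aldehyde level by reduction from diester 4. Amidation with N,O-dimethylhydroxylamine hydrochloride and iPrMgCl (THF, −20 → 0 °C) should give the bis(Weinreb amide) 2-[2-[3-[2-[methoxy(methyl)amino]-2-oxoethyl]phenoxy]-5-methoxyphenyl]-N-methoxy-N-methylacetamide F2. Reduction with LiAlH4 (THF, −78 → 0 °C) stops at the chelated tetrahedral intermediates, which release both aldehydes only on cold aqueous quench, and so comes back to the route at 6.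

Step 2. Copper insertion into the electron-rich, ortho-substituted C–Br bond may be slow, so that protodebromination or base-induced ester hydrolysis and Claisen condensation overtake the C–O coupling. The fallback reverses the polarity of the coupling and sets out from bromide 2. Miyaura borylation (B2pin2, Pd(dppf)Cl2, KOAc, dioxane, 85 °C) should give methyl 2-[5-methoxy-2-(4,4,5,5-tetramethyl-1,3,2-dioxaborolan-2-yl)phenyl]acetate F3. Oxidative removal of the pinacol unit (NaIO4, NH4OAc, acetone/H2O, rt) should give [4-methoxy-2-(2-methoxy-2-oxoethyl)phenyl]boronic acid F4. Chan–Lam coupling of F4 with phenol 3 (Cu(OAc)2, pyridine, 4 Å MS, air, CH2Cl2, rt) forms the diaryl ether at room temperature without strong base and comes back to the route at 4.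

**Further compounds**

F1 | step 5 | 2-[[2-[3-(4,5-dihydro-1H-imidazol-2-ylmethyl)phenoxy]-5-methoxyphenyl]methyl]-4,5-dihydro-1H-imidazole | COc1ccc(Oc2cccc(CC3=NCCN3)c2)c(CC2=NCCN2)c1
F2 | step 4 | 2-[2-[3-[2-[methoxy(methyl)amino]-2-oxoethyl]phenoxy]-5-methoxyphenyl]-N-methoxy-N-methylacetamide | COc1ccc(Oc2cccc(CC(=O)N(C)OC)c2)c(CC(=O)N(C)OC)c1
F3 | step 2 | methyl 2-[5-methoxy-2-(4,4,5,5-tetramethyl-1,3,2-dioxaborolan-2-yl)phenyl]acetate | COC(=O)Cc1cc(OC)ccc1B1OC(C)(C)C(C)(C)O1
F4 | step 2 | [4-methoxy-2-(2-methoxy-2-oxoethyl)phenyl]boronic acid | COC(=O)Cc1cc(OC)ccc1B(O)O
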